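**Assumption:** the target SMILES contains no stereocentre, because the C(CH3)2 carbon of the chromene carries two identical methyls. There is therefore one stereoisomer and no enantioselective step is needed. The target is 5,7,2'-trihydroxy-6-prenylisoflavone carrying a 2,2-dimethylchromene fused at C4'–C5'.

## Retrosynthetic overview
1. The C3–C1' bond is made late by Suzuki coupling of an A-ring 3-iodochromone with a B-ring chromenyl-Bpin, and global MOM removal is the last step.
2. The A-ring chromone comes first, from 2,6-dihydroxy-4-MOMO-acetophenone by enaminone formation and I2 cyclisation. The two ortho OH groups are equivalent, so there is no 5-/7-OH regiochemistry problem.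
3. The C6 prenyl is installed by the proposed new one-pot cascade: Au-catalysed tert-prenyl etherification of the chelated 5-OH with isoprene, then aromatic Claisen rearrangement. C6 is the only free ortho position of O5, so the linear prenyl ends up at C6.
4. The B-ring 2,2-dimethylchromene comes from 4-bromoresorcinol and prenal, and the resulting bromide is converted to the Bpin.
5. Ring-formation order: chromone pyranone (steps 2–3), prenyl (step 4), B-ring pyran (step 5), then the C3–C1' bond (step 8).

## Route

**Step 1**
Reactants: 1 (2,4,6-trihydroxyacetophenone), 2 (chloromethyl methyl ether)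
Product: 3 (2,6-dihydroxy-4-(methoxymethoxy)acetophenone)
Conditions: MOMCl (1.0 equiv), K2CO3, acetone, 0 °C → rt
Reagents that add atoms: MOMCl, ClCOC
Why: The 4-OH is the most acidic and is not chelated to the C=O, so it is alkylated selectively (Williamson-type MOM protection), leaving the two chelated ortho OH groups free and equivalent.

**Step 2**
Reactants: 3, 4 (N,N-dimethylformamide dimethyl acetal)
Product: 5 ((E)-3-(dimethylamino)-1-[2,6-dihydroxy-4-(methoxymethoxy)phenyl]prop-2-en-1-one)
Conditions: DMF-DMA (3 equiv), toluene, 85 °C
Reagents that add atoms: DMF-DMA, COC(OC)N(C)C (adds =CH–NMe2)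
Why: Condensation at the acetyl CH3 gives the push–pull (E)-enaminone without touching the H-bonded phenols.

**Step 3**
Reactants: 5, 6 (iodine)
Product: 7 (5-hydroxy-3-iodo-7-(methoxymethoxy)-4H-chromen-4-one)
Conditions: I2 (1.2 equiv), CHCl3, rt
Reagents that add atoms: I2, II
Why: This is the Gammill 3-iodochromone synthesis (α-iodination of the enaminone, phenol oxa-Michael addition, loss of Me2NH). The two ortho OH groups are equivalent, so only one chromone regioisomer can form.

**Step 4**
Reactants: 7, 8 (isoprene)
Product: 9 (5-hydroxy-3-iodo-7-(methoxymethoxy)-6-(3-methylbut-2-en-1-yl)-4H-chromen-4-one), formed through the in-situ intermediate 10 (3-iodo-7-MOMO-5-(2-methylbut-3-en-2-yloxy)chromone)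
Conditions: Ph3PAuNTf2 (5 mol%), isoprene (10 equiv), DCE, 60 °C, 12 h, sealed tube; then 120 °C, 6 h
Reagents that add atoms: isoprene, C=CC(C)=C (adds C5H9 as the prenyl group)
Why: Proposed new method: cationic Au(I) activates the 1,1-disubstituted alkene of isoprene so that the chelated 5-OH adds at the tertiary allylic carbon (Markovnikov), and protodeauration gives the tert-prenyl (1,1-dimethylallyl) aryl ether 10, which on heating undergoes aromatic Claisen [3,3] rearrangement to the linear prenyl at C6, the only free ortho position of O5 (no C8 product), so the net result is a formal ortho-C–H prenylation of the phenol with isoprene; the closest known reactions are Au-catalysed intermolecular hydroalkoxylation of allenes and dienes and the Claisen rearrangement of 1,1-dimethylallyl aryl ethers, and the new element is applying Au-catalysed hydroaryloxylation of isoprene to a chelation-deactivated 5-hydroxychromone as a one-pot etherification/Claisen cascade under soft conditions that avoid Friedel–Crafts C8-alkylation.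

**Step 5**
Reactants: 11 (4-bromoresorcinol), 12 (3-methylbut-2-enal, prenal)
Product: 13 (6-bromo-2,2-dimethyl-2H-chromen-7-ol)
Conditions: prenal (1.5 equiv), pyridine, 115 °C, sealed tube
Reagents that add atoms: prenal, CC(C)=CC=O (adds C5H6)
Why: Phenol ortho-alkenylation with the enal followed by oxa-6π electrocyclisation gives the 2,2-dimethylchromene. Attack at C6 (ortho to one OH, para to the other) gives the linear isomer, which is separated from the minor angular isomer by chromatography.

**Step 6**
Reactants: 13, 2 (MOMCl)
Product: 14 (6-bromo-7-(methoxymethoxy)-2,2-dimethyl-2H-chromene)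
Conditions: MOMCl (1.5 equiv), DIPEA, CH2Cl2, 0 °C → rt
Reagents that add atoms: MOMCl, ClCOC
Why: Standard phenol MOM protection, which prevents protodeboronation and Pd poisoning by the free ortho-OH in the later borylation and coupling.

**Step 7**
Reactants: 14, 15 (bis(pinacolato)diboron)
Product: 16 (2-[7-(methoxymethoxy)-2,2-dimethyl-2H-chromen-6-yl]-4,4,5,5-tetramethyl-1,3,2-dioxaborolane)
Conditions: B2pin2 (1.3 equiv), Pd(dppf)Cl2 (5 mol%), KOAc, dioxane, 90 °C
Reagents that add atoms: B2pin2, CC1(C)OB(OC1(C)C)B1OC(C)(C)C(C)(C)O1 (adds Bpin)
Why: Miyaura borylation of the aryl bromide; the chromene alkene and the MOM ether are inert.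

**Step 8**
Reactants: 9, 16
Product: 17 (5-hydroxy-7-(methoxymethoxy)-3-[7-(methoxymethoxy)-2,2-dimethyl-2H-chromen-6-yl]-6-(3-methylbut-2-en-1-yl)-4H-chromen-4-one)
Conditions: Pd(PPh3)4 (5 mol%), K2CO3 (3 equiv), dioxane/H2O 4:1, 80 °C
Reagents that add atoms: none (both coupling partners are incorporated; base and Pd leave no atoms)
Why: Suzuki–Miyaura coupling at the reactive vinylic C–I bond of the 3-iodochromone forms the C3–C1' bond, and the chelated 5-OH, the prenyl olefin and the chromene olefin are unaffected.

**Step 9**
Reactants: 17
Product: 18 (Krausianone 2)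
Conditions: TMSOTf (5 equiv), 2,2'-bipyridyl (6 equiv), MeCN, 0 °C → rt; then H2O
Reagents that add atoms: none (TMSOTf and bipyridyl are removed on aqueous work-up)
Why: TMSOTf/2,2'-bipyridyl cleaves aromatic MOM ethers through a pyridinium intermediate that water hydrolyses, under non-acidic buffered conditions that spare the acid-labile chromene and prenyl groups, giving the free 7-OH and 2'-OH.

## Compound list
1 | 2,4,6-trihydroxyacetophenone | CC(=O)c1c(O)cc(O)cc1O | starting material
2 | chloromethyl methyl ether | ClCOC | starting material
3 | 2,6-dihydroxy-4-(methoxymethoxy)acetophenone | CC(=O)c1c(O)cc(OCOC)cc1O | intermediate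
4 | N,N-dimethylformamide dimethyl acetal | COC(OC)N(C)C | starting material
5 | (E)-3-(dimethylamino)-1-[2,6-dihydroxy-4-(methoxymethoxy)phenyl]prop-2-en-1-one | CN(C)/C=C/C(=O)c1c(O)cc(OCOC)cc1O | intermediate
6 | iodine | II | starting material
7 | 5-hydroxy-3-iodo-7-(methoxymethoxy)chromone | O=c1c(I)coc2cc(OCOC)cc(O)c12 | intermediate
8 | isoprene | C=CC(C)=C | starting material
9 | 5-hydroxy-3-iodo-7-(methoxymethoxy)-6-prenylchromone | O=c1c(I)coc2cc(OCOC)c(CC=C(C)C)c(O)c12 | intermediate
10 | 3-iodo-7-(methoxymethoxy)-5-(2-methylbut-3-en-2-yloxy)chromone (formed and consumed in situ in step 4) | O=c1c(I)coc2cc(OCOC)cc(OC(C)(C)C=C)c12 | intermediate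
11 | 4-bromoresorcinol | Oc1ccc(Br)c(O)c1 | starting material
12 | 3-methylbut-2-enal | CC(C)=CC=O | starting material
13 | 6-bromo-2,2-dimethyl-2H-chromen-7-ol | CC1(C)C=Cc2cc(Br)c(O)cc2O1 | intermediate
14 | 6-bromo-7-(methoxymethoxy)-2,2-dimethyl-2H-chromene | CC1(C)C=Cc2cc(Br)c(OCOC)cc2O1 | intermediate
15 | bis(pinacolato)diboron | CC1(C)OB(OC1(C)C)B1OC(C)(C)C(C)(C)O1 | starting material
16 | 7-(methoxymethoxy)-2,2-dimethyl-2H-chromen-6-yl-Bpin | CC1(C)C=Cc2cc(B3OC(C)(C)C(C)(C)O3)c(OCOC)cc2O1 | intermediate
17 | bis-MOM isoflavone | O=c1c(-c2cc3c(cc2OCOC)OC(C)(C)C=C3)coc2cc(OCOC)c(CC=C(C)C)c(O)c12 | intermediate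
18 | Krausianone 2 | CC(C)=CCc1c(O)cc2occ(-c3cc4c(cc3O)OC(C)(C)C=C4)c(=O)c2c1O | target

## Totals and risks
Total steps: 9. Longest linear sequence: 6 steps (1, 2, 3, 4, 8, 9, from compound 1).

Three steps most likely to fail:
1. **Step 4 (proposed new Au-catalysed hydroaryloxylation/Claisen cascade).** The chelated 5-OH is a poor nucleophile, and the cation or the tertiary ether can ionise to give linear O-prenyl or C8-prenyl products.
   - Fallback (known chemistry, different approach): 5-O-allylation of 7 (allyl bromide, Cs2CO3, DMF, 60 °C), then Claisen rearrangement in PhNEt2 at 185 °C to give 6-allyl-5-hydroxy-3-iodochromone, then cross-metathesis with 2-methyl-2-butene (Grubbs II, CH2Cl2, 40 °C) to give 9.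
2. **Step 8 (hindered, ortho-substituted Suzuki coupling with a free 5-OH).** Protodeboronation of the aryl-Bpin could compete with coupling.
   - Fallback: Negishi coupling instead. Do Br–Li exchange on 14 (n-BuLi, THF, –78 °C), transmetalate with ZnCl2, and couple the arylzinc (2.5 equiv, to tolerate the 5-OH proton) with 9 using Pd(PPh3)4.
3. **Step 5 (linear vs angular chromene annulation).** The angular isomer is a likely by-product and lowers the yield.
   - Fallback: acylate 4-bromoresorcinol with 3,3-dimethylacrylic acid (TfOH), which gives 6-bromo-7-hydroxy-2,2-dimethylchroman-4-one regiospecifically by para-acylation and oxa-Michael ring closure. Then reduce with NaBH4 and dehydrate with cat. TsOH in toluene at 80 °C to obtain 13.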